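Ring A (C1–C5 and C10, drimane numbering) is opened at C1–C10 and C3–C4. This leaves a C1–C2–C3 unit, acrylonitrile, and a ring B that carries C4 as the inner carbon of an isopropenyl group on C5, which is (S)-carvone. The key step is a one-flask [3+3] annulation of a carvone-derived epoxy ketone: Michael addition builds the quaternary C10, then iron-hydride hydrogen-atom transfer turns isopropenyl into the tertiary C4 radical, which closes on the nitrile carbon C3. It exploits the gem-dimethyl C4 beside the C3 carbonyl of ring A and fixes the trans ring fusion. The epoxide later relays its configuration to C9.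

Key step: step 3

Remark on numbering: all compounds carry drimane numbers (ring A: C1–C5, C10; ring B: C5–C10; C11 = OCH2 carbon). The monocyclic precursors use the numbers their carbons will have in the target (carvone C=O = C9, its neighbouring CH2 = C10, inner isopropenyl carbon = C4).
Assumption: (S)-(+)-carvone 1, acrylonitrile 4 and isofraxidin 10 are bought.

**Step 1**
Reactants: 1 (S)-(+)-carvone
Product: 2 6-methylcarvone (both epimers at C10)
Conditions: LiN(i-Pr)2, THF, −78 °C; MeI, −78 to 0 °C
Reagents that add atoms: iodomethane, CI
Why: Kinetic enolisation of the cross-conjugated enone at the CH2 that becomes C10 and SN2 methylation of the lithium enolate should give the methyl ketone, whose new centre need not be controlled because step 3 makes it trigonal again.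

**Step 2**
Reactants: 2 6-methylcarvone
Product: 3 epoxy ketone (oxirane trans to isopropenyl)
Conditions: 30% aq H2O2, NaOH (cat.), MeOH, 0 °C
Reagents that add atoms: hydrogen peroxide, OO
Why: Weitz–Scheffer nucleophilic epoxidation should place the oxirane trans to the isopropenyl group (hydroperoxide attacks C7 anti to the C5 substituent, as with carvone itself), which fixes the C7–O configuration used in steps 6 and 7 and removes the enone that would otherwise capture the nitrile-stabilised carbanion of step 3.

**Step 3**
Reactants: 3 epoxy ketone; 4 acrylonitrile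
Product: 7 epoxy diketone 7,8-epoxy-11-nordrimane-3,9-dione, via keto nitrile 5 (not isolated), via ketimine 6 (not isolated)
Conditions: KOt-Bu (10 mol %), t-BuOH/THF, 0 °C; then AcOH, evaporation of volatiles; then Fe(acac)3 (30 mol %), PhSiH3, EtOH, 60 °C; then 1 M aq HCl, THF, 0 °C
Reagents that add atoms: water, O
Why: Catalytic KOt-Bu can deprotonate 3 only at C10 (the other carbon next to the carbonyl is the fully substituted oxirane carbon C8), and the enolate adds to acrylonitrile to make C1–C10; after neutralisation and removal of excess acrylonitrile, the iron hydride formed from Fe(acac)3 and PhSiH3 transfers a hydrogen atom to the CH2 terminus of the isopropenyl group, and the tertiary C4 radical closes ring A by 6-exo-dig attack on the nitrile carbon C3, the iminyl radical being reduced to ketimine 6, which aqueous acid hydrolyses to the C3 ketone. The closest known reaction types are the base-catalysed cyanoethylation of an α-branched ketone and the metal-hydride hydrogen-atom-transfer cyclisation of alkenyl nitriles to α-quaternary cyclic ketones. The quaternary stereocentre C10 is set in the Michael step, in which acrylonitrile should approach the enolate face anti to the neighbouring C5 isopropenyl group (methyl then cis and side chain trans to it), and no new centre is formed in the radical step. Ring A can close only from the conformer with the C10 chain and the C5 radical both equatorial, so the trans ring fusion (5-H anti to the 10-methyl group) follows from that relationship. The step needs Markovnikov hydrogen-atom transfer to the 1,1-disubstituted alkene in the presence of the epoxy ketone and ring closure that outruns reduction of the radical; masking the enone as its epoxide excludes a second, intramolecular Michael addition to a bicyclo[2.2.2]octanone, and stripping the acrylonitrile excludes intermolecular Giese addition.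

**Step 4**
Reactants: 7 epoxy diketone
Product: 8 silyl enol ether 3-(triisopropylsilyloxy)-7,8-epoxy-11-nordrim-2-en-9-one
Conditions: KN(SiMe3)2, THF, −78 °C; i-Pr3SiOTf, −78 to 0 °C
Reagents that add atoms: triisopropylsilyl triflate, CC(C)[Si](OS(=O)(=O)C(F)(F)F)(C(C)C)C(C)C
Why: Regiospecific enolate O-silylation, since only C2 carries hydrogens next to a carbonyl (C4, C8 and C10 are fully substituted), should give a single silyl enol ether that masks C3 in steps 5 to 7 and is the handle for the last step.

**Step 5**
Reactants: 8 silyl enol ether
Product: 9 alkenyl oxirane 7,8-epoxy-3-(triisopropylsilyloxy)drima-2,9(11)-diene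
Conditions: Ph3PCH3Br, KN(SiMe3)2, toluene, 0 to 80 °C
Reagents that add atoms: methyltriphenylphosphonium bromide, C[P+](c1ccccc1)(c1ccccc1)c1ccccc1.[Br-]
Why: Wittig methylenation of the non-enolisable C9 ketone should give the alkenyl oxirane without touching the silyl enol ether; heating is planned because C9 lies between two fully substituted carbons.

**Step 6**
Reactants: 9 alkenyl oxirane; 10 isofraxidin
Product: 11 allylic alcohol aryl ether (7-OH on the face of 5-H, C8=C9)
Conditions: Pd(PPh3)4 (5 mol %), THF, rt
Reagents that add atoms: none
Why: Tsuji–Trost opening of the alkenyl oxirane, in which zerovalent palladium ionises the allylic C8–O bond, the C7 alkoxide deprotonates the phenol and the phenoxide should attack the unhindered CH2 terminus C11 of the π-allyl complex instead of the quaternary C8 (1,4-addition), forms the C11–O bond of the target and leaves the C7 carbinol centre untouched.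

**Step 7**
Reactants: 11 allylic alcohol aryl ether
Product: 14 transposed aryl ether (C7=C8, CH2OAr on the face of 5-H), via sulfonylhydrazine 12 (not isolated), via allylic diazene 13 (not isolated)
Conditions: 2-O2NC6H4SO2NHNH2, PPh3, EtO2CN=NCO2Et, N-methylmorpholine, −30 °C to rt
Reagents that add atoms: none
Why: Reductive 1,3-transposition of an allylic alcohol through a monoalkyl diazene (Mitsunobu displacement at C7 by the sulfonyl hydrazide with inversion, loss of the sulfinic acid, retro-ene loss of N2) should shift the double bond to C7=C8 and deliver hydrogen to C9 suprafacially from the face of the C7–N bond, which is the face of the 10-methyl group, so that C9 is set with CH2OAr on the face of 5-H; the azodicarboxylate is consumed by PPh3 before it can aminate the silyl enol ether, and the amine solvent buffers the sulfinic acid.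

**Step 8**
Reactants: 14 transposed aryl ether
Product: 15 target CNP0330704.1
Conditions: Pd(OAc)2 (1.1 equiv), DMSO/MeCN, 40 °C
Reagents that add atoms: none
Why: Saegusa–Ito oxidation, in which the silyl enol ether gives a C2 palladium enolate and β-hydride elimination towards C1, should give the C1=C2 enone as the only possible regioisomer, since C4 and C10 are quaternary.

**Compound list**
1 | (S)-(+)-carvone, (5S)-2-methyl-5-(prop-1-en-2-yl)cyclohex-2-en-1-one | CC1=CC[C@@H](CC1=O)C(C)=C | starting material
2 | 6-methylcarvone, (5S,6RS)-2,6-dimethyl-5-(prop-1-en-2-yl)cyclohex-2-en-1-one (both epimers at C10) | CC1=CC[C@@H](C(C)C1=O)C(C)=C | intermediate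
3 | epoxy ketone, (1S,3RS,4S,6S)-1,3-dimethyl-4-(prop-1-en-2-yl)-7-oxabicyclo[4.1.0]heptan-2-one (oxirane trans to isopropenyl; both epimers at C10) | O=C1C(C)[C@@H](C(C)=C)C[C@@H]2O[C@@]21C | intermediate
4 | acrylonitrile | C=CC#N | starting material
5 | keto nitrile (not isolated): 3 carrying a 2-cyanoethyl group on C10, cyanoethyl trans and methyl cis to the isopropenyl group on C5 | N#CCC[C@]1(C)[C@@H](C(C)=C)C[C@@H]2O[C@]2(C)C1=O | intermediate
6 | ketimine (not isolated): 3-imino-7,8-epoxy-11-nordriman-9-one, trans-fused, 10-methyl anti to 5-H, oxirane oxygen on the face of 5-H | CC1(C)C(=N)CC[C@@]2(C)C(=O)[C@@]3(C)O[C@H]3C[C@H]12 | intermediate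
7 | epoxy diketone: 7,8-epoxy-11-nordrimane-3,9-dione, trans-fused, 10-methyl anti to 5-H, oxirane oxygen on the face of 5-H | CC1(C)C(=O)CC[C@@]2(C)C(=O)[C@@]3(C)O[C@H]3C[C@H]12 | intermediate
8 | silyl enol ether: 3-(triisopropylsilyloxy)-7,8-epoxy-11-nordrim-2-en-9-one, configuration as in 7 | CC1(C)C(O[Si](C(C)C)(C(C)C)C(C)C)=CC[C@@]2(C)C(=O)[C@@]3(C)O[C@H]3C[C@H]12 | intermediate
9 | alkenyl oxirane: 7,8-epoxy-3-(triisopropylsilyloxy)drima-2,9(11)-diene, configuration as in 7 | CC1(C)C(O[Si](C(C)C)(C(C)C)C(C)C)=CC[C@@]2(C)C(=C)[C@@]3(C)O[C@H]3C[C@H]12 | intermediate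
10 | isofraxidin, 7-hydroxy-6,8-dimethoxy-2H-chromen-2-one | COc1cc2ccc(=O)oc2c(OC)c1O | starting material
11 | allylic alcohol aryl ether: 7-{[7-hydroxy-3-(triisopropylsilyloxy)drima-2,8-dien-11-yl]oxy}-6,8-dimethoxycoumarin, 7-OH on the face of 5-H | CC1(C)C(O[Si](C(C)C)(C(C)C)C(C)C)=CC[C@@]2(C)C(COc3c(OC)cc4ccc(=O)oc4c3OC)=C(C)[C@@H](O)C[C@H]12 | intermediate
12 | sulfonylhydrazine (not isolated): 11 with the 7-OH replaced, with inversion, by N(NH2)SO2C6H4-2-NO2 | CC1(C)C(O[Si](C(C)C)(C(C)C)C(C)C)=CC[C@@]2(C)C(COc3c(OC)cc4ccc(=O)oc4c3OC)=C(C)[C@H](N(N)S(=O)(=O)c5ccccc5[N+](=O)[O-])C[C@H]12 | intermediate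
13 | allylic diazene (not isolated): 12 after loss of the sulfinic acid, N=NH on C7 on the face of the 10-methyl group | CC1(C)C(O[Si](C(C)C)(C(C)C)C(C)C)=CC[C@@]2(C)C(COc3c(OC)cc4ccc(=O)oc4c3OC)=C(C)[C@H](N=N)C[C@H]12 | intermediate
14 | transposed aryl ether: 7-{[3-(triisopropylsilyloxy)drima-2,7-dien-11-yl]oxy}-6,8-dimethoxycoumarin, CH2OAr on C9 on the face of 5-H, 10-methyl on the other face | CC1(C)C(O[Si](C(C)C)(C(C)C)C(C)C)=CC[C@@]2(C)[C@@H](COc3c(OC)cc4ccc(=O)oc4c3OC)C(C)=CC[C@H]12 | intermediate
15 | CNP0330704.1, 7-{[(1S,4aS,8aR)-2,5,5,8a-tetramethyl-6-oxo-1,4,4a,5,6,8a-hexahydronaphthalen-1-yl]methoxy}-6,8-dimethoxy-2H-chromen-2-one | COc1cc2ccc(=O)oc2c(OC)c1OC[C@H]1C(C)=CC[C@@H]2C(C)(C)C(=O)C=C[C@]21C | target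

Total step count: 8.
Longest linear sequence: 8 steps, from (S)-(+)-carvone 1; acrylonitrile 4 and isofraxidin 10 enter as bought reagents.

**Steps most likely to fail**

Step 3. The tertiary C4 radical may be reduced by hydrogen-atom capture before it closes on the weakly accepting nitrile. The Michael addition may also show poor facial selectivity, because the oxirane oxygen lies on the face the acceptor must approach. The fallback sets out from 3 and makes the two bonds in separate steps with a faster radical trap. The lithium enolate of 3 (LiN(i-Pr)2, THF/DMPU, −78 °C) is alkylated with 2-(2-iodoethyl)-1,3-dioxolane to give the keto acetal F1. Mild hydrolysis (pyridinium tosylate, acetone/water) gives the keto aldehyde F2. Hydrogen-atom-transfer cyclisation (Fe(acac)3, PhSiH3, EtOH) of the C4 radical onto the aldehyde carbonyl gives the hydroxy ketone F3 as a mixture of C3 epimers. Dess–Martin oxidation of F3 comes back to the route at 7.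

Step 5. The ylide may fail to add to the carbonyl shielded on both sides, with base-induced opening of the oxirane taking over on prolonged heating. The fallback sets out from 8 and brings in C11 by a sigmatropic shift instead of an olefination. Wharton transposition of 8 (N2H4·H2O, AcOH, MeOH) gives the allylic alcohol F4 (7-OH on the face of 5-H, C8=C9). O-alkylation (KH, Bu3SnCH2I, THF) gives the stannylmethyl ether F5. Tin–lithium exchange (n-BuLi, THF, −78 °C) triggers a [2,3]-Wittig–Still rearrangement that places CH2OH on C9 on the face of 5-H and forms C7=C8, giving the homoallylic alcohol F6. Mitsunobu etherification of F6 with isofraxidin 10 (PPh3, i-PrO2CN=NCO2i-Pr, THF) comes back to the route at 14, so steps 5 to 7 are bypassed.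

Step 7. The activated allylic alcohol may ionise to an allyl cation, which loses the clean inversion at C7 and hence the configuration at C9, or it may eliminate to a diene. The fallback sets out from 11 and uses a palladium-bound hydride instead of a diazene. Formylation of 11 (acetic formic anhydride, pyridine) gives the allylic formate F7. Pd(OAc)2 with n-Bu3P in THF at reflux should ionise F7 anti to the formate, lose CO2 and deliver hydride from palladium to the more substituted terminus C9 on the face of the 10-methyl group. This comes back to the route at 14.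

**Further compounds**
F1 | step 3 | keto acetal: 3 carrying a 2-(1,3-dioxolan-2-yl)ethyl group on C10, trans to isopropenyl | O1CCOC1CC[C@]3(C)[C@@H](C(C)=C)C[C@@H]2O[C@]2(C)C3=O
F2 | step 3 | keto aldehyde: 3 carrying a 3-oxopropyl group on C10, trans to isopropenyl | O=CCC[C@]1(C)[C@@H](C(C)=C)C[C@@H]2O[C@]2(C)C1=O
F3 | step 3 | hydroxy ketone: 3-hydroxy-7,8-epoxy-11-nordriman-9-one, both C3 epimers, otherwise as 7 | CC1(C)C(O)CC[C@@]2(C)C(=O)[C@@]3(C)O[C@H]3C[C@H]12
F4 | step 5 | allylic alcohol: 3-(triisopropylsilyloxy)-11-nordrima-2,8-dien-7-ol, 7-OH on the face of 5-H | CC1(C)C(O[Si](C(C)C)(C(C)C)C(C)C)=CC[C@@]2(C)C=C(C)[C@@H](O)C[C@H]12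
F5 | step 5 | stannylmethyl ether: tributylstannylmethyl ether of F4 | CC1(C)C(O[Si](C(C)C)(C(C)C)C(C)C)=CC[C@@]2(C)C=C(C)[C@@H](OC[Sn](CCCC)(CCCC)CCCC)C[C@H]12
F6 | step 5 | homoallylic alcohol: 3-(triisopropylsilyloxy)drima-2,7-dien-11-ol, CH2OH on C9 on the face of 5-H | CC1(C)C(O[Si](C(C)C)(C(C)C)C(C)C)=CC[C@@]2(C)[C@@H](CO)C(C)=CC[C@H]12
F7 | step 7 | allylic formate: formate ester of 11 at the 7-hydroxyl | CC1(C)C(O[Si](C(C)C)(C(C)C)C(C)C)=CC[C@@]2(C)C(COc3c(OC)cc4ccc(=O)oc4c3OC)=C(C)[C@@H](OC=O)C[C@H]12
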